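## Retrosynthetic overview
1. Acid 21 comes from methyl ester 20. The C2–C3 bond of 20 comes from a silyl ketene acetal and the peroxycarbenium ion of 3-methoxy-1,2-dioxolane 17; this sets C3, trans to the long arm.
2. 17 comes from a β-hydroperoxy ketone, and that from hydroperoxy alcohol 14. 14 comes from opening oxetane 13 with H2O2 at its tertiary carbon, with inversion, which turns C5–O into C5–OO.
3. 13 comes from 1,3-diol 11 through the key C3–C4 bond. C3, later the carbonyl/peroxyketal carbon, enters as a nucleophile (α-boryl carbanion from 9) and opens the CH2 end of oxirane 8.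
4. 8 comes from methyl ketone 7 by catalytic asymmetric methylene transfer (sets C5). 7 comes from asymmetric conjugate addition of the side-chain Grignard reagent to pent-3-en-2-one (sets C7), and the bromodiene 4 comes from an HWE reaction.
5. Ring order: oxirane (step 4), oxetane (step 6), 1,2-dioxolane (step 8). Only the dioxolane stays.

Atom labels C1–C17 count along the acid chain of the target: C1 = CO2H, C3 and C5 = dioxolane carbons, C7 = CHMe.

Assumption: in steps 3 and 4 the ligand antipode written is taken to be the one that gives the drawn configuration; both antipodes are sold, so the other is used if the sense is opposite.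

## Route

Step 1
Reactants: 1 ethyl 7-bromoheptanoate
Product: 2 7-bromoheptanal
Conditions: i-Bu2AlH (1.05 equiv), CH2Cl2, −78 °C; aq potassium sodium tartrate
Reagents that add atoms: none
Why: Partial ester reduction stops at the tetrahedral aluminium hemiacetal at −78 °C and releases the aldehyde on work-up; the primary bromide is untouched and no stereocentre is involved.

Step 2
Reactants: 2 7-bromoheptanal; 3 diethyl cinnamylphosphonate
Product: 4 [(1E,3E)-10-bromodeca-1,3-dien-1-yl]benzene
Conditions: 3, n-BuLi, THF, −78 °C; then 2, −78 °C to rt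
Reagents that add atoms: none
Why: Horner–Wadsworth–Emmons olefination with the allylic phosphonate anion gives the new C=C mainly as the E isomer and keeps the cinnamyl E alkene, and at −78 °C the aldehyde outcompetes the alkyl bromide as electrophile.

Step 3
Reactants: 4 [(1E,3E)-10-bromodeca-1,3-dien-1-yl]benzene; 5 (E)-pent-3-en-2-one
Product: 7 (4R,11E,13E)-4-methyl-14-phenyltetradeca-11,13-dien-2-one, via alkylmagnesium bromide 6 (not isolated)
Conditions: Mg, Et2O, reflux; then CuBr·SMe2 (5 mol %), (S)-1-[(RP)-2-(diphenylphosphino)ferrocenyl]ethyldicyclohexylphosphine (6 mol %), t-BuOMe, −75 °C, slow addition of 5; then 1 M aq HCl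
Reagents that add atoms: magnesium, [Mg] (ends up only in intermediate 6)
Why: Copper-catalysed asymmetric conjugate addition of a Grignard reagent to a linear enone, in which the ferrocenyl diphosphine–CuBr complex sends the alkyl group to one enone face and sets C7 as R (ee above 90% is usual for linear partners); the remote diene is inert.

Step 4
Reactants: 7 (4R,11E,13E)-4-methyl-14-phenyltetradeca-11,13-dien-2-one
Product: 8 (2S)-2-methyl-2-[(2R,9E,11E)-2-methyl-12-phenyldodeca-9,11-dien-1-yl]oxirane
Conditions: Me2S(O)=CH2 (1.2 equiv, from Me3S(O)Cl and NaH in THF), LaLi3[(S)-binaphthoxide]3 (5 mol %), [2,4,6-(MeO)3C6H2]3P=O (5 mol %), MS 5 Å, THF, rt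
Reagents that add atoms: dimethyloxosulfonium methylide, C[S+](C)(=O)[CH2-]
Why: Catalytic asymmetric Corey–Chaykovsky epoxidation, in which the lanthanum–lithium binaphthoxide/phosphine oxide catalyst binds ketone and ylide together and tells CH3 from CH2R, so methylene arrives on one face under catalyst control and sets C5 as the S oxirane.

Step 5 (key step)
Reactants: 8 (2S)-2-methyl-2-[(2R,9E,11E)-2-methyl-12-phenyldodeca-9,11-dien-1-yl]oxirane; 9 2,2'-(ethane-1,1-diyl)bis(4,4,5,5-tetramethyl-1,3,2-dioxaborolane)
Product: 11 (4S,6R,13E,15E)-4,6-dimethyl-16-phenylhexadeca-13,15-diene-2,4-diol (both C2 epimers), via hydroxy boronate 10 (not isolated)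
Conditions: 9 (2 equiv), CuI (10 mol %), LiOt-Bu (2.5 equiv), THF, 60 °C; then 30% aq H2O2, 3 M aq NaOH, 0 °C
Reagents that add atoms: hydrogen peroxide, OO
Why: Proposed new method: tert-butoxide adds to one boron of 9 and the ate complex hands an α-boryl ethyl carbanion to monovalent copper, a reversed-polarity equivalent of the acetyl/1-hydroxyethyl anion, which attacks the unsubstituted oxirane carbon in SN2 fashion, so that two carbons that are both electrophiles in normal reactivity (the future carbonyl carbon C3 and the oxirane CH2 C4) are joined while the C5–O bond and its configuration stay untouched, and C–B oxidation then gives the diol at exactly the oxidation level the oxetane needs; the closest known reactions are the alkoxide-promoted deborylative alkylation of geminal bis(boronates) and the CuI/LiOt-Bu coupling of diborylmethane with terminal epoxides, the new points being the methyl-bearing reagent and the 2,2-disubstituted epoxide, and the new C3 carbinol centre forms as a mixture that is erased in step 8.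

Step 6
Reactants: 11 (4S,6R,13E,15E)-4,6-dimethyl-16-phenylhexadeca-13,15-diene-2,4-diol
Product: 13 (2S)-2,4-dimethyl-2-[(2R,9E,11E)-2-methyl-12-phenyldodeca-9,11-dien-1-yl]oxetane (both C4 epimers), via secondary mesylate 12 (not isolated)
Conditions: MsCl, Et3N, CH2Cl2, −20 °C; then KOt-Bu, THF, 0 °C to rt
Reagents that add atoms: methanesulfonyl chloride, CS(=O)(=O)Cl (ends up only in intermediate 12)
Why: The secondary alcohol is sulfonylated selectively over the tertiary one and an intramolecular Williamson etherification (4-exo-tet) closes the oxetane; C5 keeps its configuration because its C–O bond is not broken, and C3 inverts but is stereochemically irrelevant.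

Step 7
Reactants: 13 (2S)-2,4-dimethyl-2-[(2R,9E,11E)-2-methyl-12-phenyldodeca-9,11-dien-1-yl]oxetane
Product: 14 (4R,6R,13E,15E)-4-hydroperoxy-4,6-dimethyl-16-phenylhexadeca-13,15-dien-2-ol (both C2 epimers)
Conditions: anhydrous H2O2 in Et2O (10 equiv), Me3SiOTf (0.2 equiv), Et2O, −78 to −25 °C
Reagents that add atoms: hydrogen peroxide, OO
Why: Lewis-acid-catalysed perhydrolysis of an oxetane, in which the activated ring is opened by H2O2 at the tertiary carbon in a loose SN2 process with inversion, turning (S)-C5–O into the (R)-C5–OO centre of the target; low temperature and catalytic acid are chosen to spare the diene.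

Step 8
Reactants: 14 (4R,6R,13E,15E)-4-hydroperoxy-4,6-dimethyl-16-phenylhexadeca-13,15-dien-2-ol
Product: 17 (5R)-3-methoxy-3,5-dimethyl-5-[(2R,9E,11E)-2-methyl-12-phenyldodeca-9,11-dien-1-yl]-1,2-dioxolane (both C3 anomers), via hydroperoxy ketone 15 (not isolated), via dioxolan-3-ol 16 (not isolated)
Conditions: Dess–Martin periodinane, CH2Cl2, 0 °C; then MeOH, pyridinium p-toluenesulfonate (10 mol %), rt
Reagents that add atoms: methanol, CO
Why: Dess–Martin oxidation of the secondary alcohol should outrun any reaction at the tertiary hydroperoxide, the β-hydroperoxy ketone closes by itself to the five-membered peroxyhemiketal, and acid-catalysed exchange with methanol gives the storable peroxyketal; C5 is untouched and C3 becomes planar in step 9.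

Step 9
Reactants: 17 (5R)-3-methoxy-3,5-dimethyl-5-[(2R,9E,11E)-2-methyl-12-phenyldodeca-9,11-dien-1-yl]-1,2-dioxolane; 18 tert-butyl[(1-methoxyethenyl)oxy]dimethylsilane
Product: 20 methyl 2-[(3S,5R)-3,5-dimethyl-5-[(2R,9E,11E)-2-methyl-12-phenyldodeca-9,11-dien-1-yl]-1,2-dioxolan-3-yl]acetate, via peroxycarbenium ion 19 (not isolated)
Conditions: TiCl4 (1.1 equiv), 18 (2.5 equiv), CH2Cl2, −78 °C; then H2O
Reagents that add atoms: none
Why: Mukaiyama-type alkylation of a peroxycarbenium ion, in which TiCl4 ionises the C3–OMe bond and the ketene acetal adds to planar 19 mainly from the face anti to the larger, β-branched C5 arm (inside attack on the envelope that holds that arm pseudo-equatorial), giving the 3,5-trans (3S) ester as the major isomer; the selectivity is modest (about 2:1 expected) and the 3-epimer is removed by chromatography at this ester stage.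

Step 10
Reactants: 20 methyl 2-[(3S,5R)-3,5-dimethyl-5-[(2R,9E,11E)-2-methyl-12-phenyldodeca-9,11-dien-1-yl]-1,2-dioxolan-3-yl]acetate
Product: 21 2-[(3S,5R)-3,5-dimethyl-5-[(2R,9E,11E)-2-methyl-12-phenyldodeca-9,11-dien-1-yl]-1,2-dioxolan-3-yl]acetic acid
Conditions: LiOH, THF/H2O 3:1, 0 °C to rt; then 1 M aq HCl to pH 3
Reagents that add atoms: lithium hydroxide, [Li+].[OH-]
Why: Saponification at the ester carbonyl; both peroxide carbons are fully substituted, so base-induced Kornblum–DeLaMare cleavage cannot occur, and no stereocentre is touched.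

## Compound list
1 | ethyl 7-bromoheptanoate | CCOC(=O)CCCCCCBr | starting material
2 | 7-bromoheptanal | O=CCCCCCCBr | intermediate
3 | diethyl cinnamylphosphonate | CCOP(=O)(C/C=C/c1ccccc1)OCC | starting material
4 | [(1E,3E)-10-bromodeca-1,3-dien-1-yl]benzene | BrCCCCCC/C=C/C=C/c1ccccc1 | intermediate
5 | (E)-pent-3-en-2-one | C/C=C/C(C)=O | starting material
6 | [(7E,9E)-10-phenyldeca-7,9-dien-1-yl]magnesium bromide | Br[Mg]CCCCCC/C=C/C=C/c1ccccc1 | intermediate (not isolated)
7 | (4R,11E,13E)-4-methyl-14-phenyltetradeca-11,13-dien-2-one | C[C@H](CCCCCC/C=C/C=C/c1ccccc1)CC(C)=O | intermediate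
8 | (2S)-2-methyl-2-[(2R,9E,11E)-2-methyl-12-phenyldodeca-9,11-dien-1-yl]oxirane | C[C@H](CCCCCC/C=C/C=C/c1ccccc1)C[C@@]1(C)CO1 | intermediate
9 | 2,2'-(ethane-1,1-diyl)bis(4,4,5,5-tetramethyl-1,3,2-dioxaborolane) | CC(B1OC(C)(C)C(C)(C)O1)B1OC(C)(C)C(C)(C)O1 | starting material
10 | (6R,13E,15E)-4,6-dimethyl-16-phenyl-2-(4,4,5,5-tetramethyl-1,3,2-dioxaborolan-2-yl)hexadeca-13,15-dien-4-ol, carbinol carbon arranged as in 8 and 11, both C2 epimers | C[C@H](CCCCCC/C=C/C=C/c1ccccc1)C[C@@](O)(C)CC(C)B1OC(C)(C)C(C)(C)O1 | intermediate (not isolated)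
11 | (4S,6R,13E,15E)-4,6-dimethyl-16-phenylhexadeca-13,15-diene-2,4-diol, both C2 epimers | C[C@H](CCCCCC/C=C/C=C/c1ccccc1)C[C@@](O)(C)CC(C)O | intermediate
12 | (4S,6R,13E,15E)-4-hydroxy-4,6-dimethyl-16-phenylhexadeca-13,15-dien-2-yl methanesulfonate, both C2 epimers | C[C@H](CCCCCC/C=C/C=C/c1ccccc1)C[C@@](O)(C)CC(C)OS(C)(=O)=O | intermediate (not isolated)
13 | (2S)-2,4-dimethyl-2-[(2R,9E,11E)-2-methyl-12-phenyldodeca-9,11-dien-1-yl]oxetane, both C4 epimers | C[C@H](CCCCCC/C=C/C=C/c1ccccc1)C[C@@]1(C)CC(C)O1 | intermediate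
14 | (4R,6R,13E,15E)-4-hydroperoxy-4,6-dimethyl-16-phenylhexadeca-13,15-dien-2-ol, both C2 epimers | C[C@H](CCCCCC/C=C/C=C/c1ccccc1)C[C@](OO)(C)CC(C)O | intermediate
15 | (4R,6R,13E,15E)-4-hydroperoxy-4,6-dimethyl-16-phenylhexadeca-13,15-dien-2-one | C[C@H](CCCCCC/C=C/C=C/c1ccccc1)C[C@](OO)(C)CC(C)=O | intermediate (not isolated)
16 | (5R)-3,5-dimethyl-5-[(2R,9E,11E)-2-methyl-12-phenyldodeca-9,11-dien-1-yl]-1,2-dioxolan-3-ol, both C3 anomers | C[C@H](CCCCCC/C=C/C=C/c1ccccc1)C[C@]1(C)CC(C)(O)OO1 | intermediate (not isolated)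
17 | (5R)-3-methoxy-3,5-dimethyl-5-[(2R,9E,11E)-2-methyl-12-phenyldodeca-9,11-dien-1-yl]-1,2-dioxolane, both C3 anomers | C[C@H](CCCCCC/C=C/C=C/c1ccccc1)C[C@]1(C)CC(C)(OC)OO1 | intermediate
18 | tert-butyl[(1-methoxyethenyl)oxy]dimethylsilane | C=C(OC)O[Si](C)(C)C(C)(C)C | starting material
19 | (5R)-3,5-dimethyl-5-[(2R,9E,11E)-2-methyl-12-phenyldodeca-9,11-dien-1-yl]-1,2-dioxolan-3-ylium (peroxycarbenium ion) | C[C@H](CCCCCC/C=C/C=C/c1ccccc1)C[C@]1(C)CC(C)=[O+]O1 | intermediate (not isolated)
20 | methyl 2-[(3S,5R)-3,5-dimethyl-5-[(2R,9E,11E)-2-methyl-12-phenyldodeca-9,11-dien-1-yl]-1,2-dioxolan-3-yl]acetate | C[C@H](CCCCCC/C=C/C=C/c1ccccc1)C[C@]1(C)C[C@@](C)(CC(=O)OC)OO1 | intermediate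
21 | 2-[(3S,5R)-3,5-dimethyl-5-[(2R,9E,11E)-2-methyl-12-phenyldodeca-9,11-dien-1-yl]-1,2-dioxolan-3-yl]acetic acid | C[C@H](CCCCCC/C=C/C=C/c1ccccc1)C[C@]1(C)C[C@@](C)(CC(=O)O)OO1 | target

## Step count and risks
Total steps: 10. Longest linear sequence: 10 (1 to 21).

**Step 5.** The secondary α-boryl copper nucleophile may be too hindered for the neopentyl-like oxirane CH2. The fallback sets out from 8 and comes back at 11.
- The smaller formyl anion equivalent 2-lithio-1,3-dithiane opens 8 in THF/DMPU to give the hydroxy dithiane F1.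
- MeI/CaCO3 in aqueous MeCN unmasks the β-hydroxy aldehyde F2.
- MeMgBr adds to the aldehyde and gives diol 11.
- The C3–C4 bond is still made with C3 as the nucleophile, and C5 is again untouched.

**Step 7.** Possible problems are partial SN1 leakage at C5, attack of the acid on the diene, and low yield. The fallback sets out from 11 and comes back at 16.
- The secondary alcohol of 11 is oxidised with Dess–Martin periodinane to the β-hydroxy ketone F3.
- Catalytic TsOH dehydrates F3 to the enone F4.
- Aqueous H2O2 adds in a conjugate sense under iminium catalysis by a 9-amino-9-deoxy-epi-quinine trichloroacetate salt, and the adduct closes to 16, which goes on with MeOH and pyridinium p-toluenesulfonate as in step 8.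
- C5 then rests on catalyst control plus chromatographic removal of its epimer, which is a diastereomer because of C7.

**Step 9.** Face selectivity at C3 may approach 1:1. The fallback sets out from 17 and comes back at 21.
- The chlorotitanium enolate of commercial 3-acetyl-4-isopropyl-1,3-thiazolidine-2-thione is made with TiCl4 and i-Pr2NEt in CH2Cl2 at −78 °C. The auxiliary is used as whichever enantiomer proves to be the matched one.
- This enolate is combined with 17 and SnCl4 to give the acyl thiazolidinethione F5. Reagent control is thereby added to the substrate bias, and the yellow diastereomers separate easily.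
- LiOH removes the auxiliary and gives 21 directly, so the step count does not change.

## Further compounds
F1 | step 5 | (2S,4R,11E,13E)-1-(1,3-dithian-2-yl)-2,4-dimethyl-14-phenyltetradeca-11,13-dien-2-ol | C[C@H](CCCCCC/C=C/C=C/c1ccccc1)C[C@@](O)(C)CC1SCCCS1
F2 | step 5 | (3S,5R,12E,14E)-3-hydroxy-3,5-dimethyl-15-phenylpentadeca-12,14-dienal | C[C@H](CCCCCC/C=C/C=C/c1ccccc1)C[C@@](O)(C)CC=O
F3 | step 7 | (4S,6R,13E,15E)-4-hydroxy-4,6-dimethyl-16-phenylhexadeca-13,15-dien-2-one | C[C@H](CCCCCC/C=C/C=C/c1ccccc1)C[C@@](O)(C)CC(C)=O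
F4 | step 7 | (3E,6R,13E,15E)-4,6-dimethyl-16-phenylhexadeca-3,13,15-trien-2-one | C[C@H](CCCCCC/C=C/C=C/c1ccccc1)C/C(C)=C/C(C)=O
F5 | step 9 | 1-(4-isopropyl-2-sulfanylidene-1,3-thiazolidin-3-yl)-2-[(3S,5R)-3,5-dimethyl-5-[(2R,9E,11E)-2-methyl-12-phenyldodeca-9,11-dien-1-yl]-1,2-dioxolan-3-yl]ethan-1-one (the structure does not show the hand of the auxiliary) | C[C@H](CCCCCC/C=C/C=C/c1ccccc1)C[C@]1(C)C[C@@](C)(CC(=O)N2C(C(C)C)CSC2=S)OO1
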